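**Retrosynthetic overview**
- The 8-OH comes from an 8-CHO by Dakin-type Baeyer–Villiger oxidation. The aldehyde of the A-ring starting material is carried as a masked phenol, so the 8-OH/5,7-OMe pattern never needs selective (de)methylation.
- The pyranone ring comes from lactonisation of a (Z)-β,β-diaryl acrylate. The key disconnection is C4–C4a, between the carbon of an ortho-iodophenol and the β-carbon of a β-boryl enoate (a β-acylvinyl anion, d3 homoenolate-type synthon). Both carbons are acceptor sites in their parent aryl iodide and enol triflate.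
- The β-boryl enoate comes from the (Z)-enol triflate of ethyl 3,4-dimethoxybenzoylacetate. The iodophenol comes from 2-hydroxy-4,6-dimethoxybenzaldehyde by iodination ortho to OH.
- Ring order: both benzene rings are bought. The only ring formed is the lactone, closed in the same pot as the C–C coupling. The oxidation to the 8-phenol is last.

Assumption: the target is achiral (no stereocentre, axis or stereogenic double bond), so "single enantiomer" needs no stereocontrol; only the alkene geometry of the acyclic enoate intermediates matters.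

**Route**

Step 1
Reactants: 1 2-hydroxy-4,6-dimethoxybenzaldehyde
Product: 2 2-hydroxy-3-iodo-4,6-dimethoxybenzaldehyde
Conditions: BnMe3N+ ICl2− (1.05 equiv), CaCO3 (1.5 equiv), CH2Cl2/MeOH (5:2), rt
Reagents that add atoms: benzyltrimethylammonium dichloroiodate, C[N+](C)(C)Cc1ccccc1.Cl[I-]Cl
Why: Electrophilic aromatic iodination (SEAr) by ICl2− is expected ortho to the hydrogen-bonded phenol (C3, also para to the 6-OMe and less hindered than C5 between two OMe groups), the selectivity this reagent shows with chelated hydroxy-aryl carbonyl compounds; CaCO3 removes HCl so the aldehyde and ethers are untouched.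

Step 2
Reactants: 3 ethyl 3-(3,4-dimethoxyphenyl)-3-oxopropanoate
Product: 4 ethyl (2Z)-3-(3,4-dimethoxyphenyl)-3-{[(trifluoromethyl)sulfonyl]oxy}prop-2-enoate
Conditions: Tf2O (1.3 equiv), sat. aq LiOH, toluene, 5–10 °C
Reagents that add atoms: trifluoromethanesulfonic anhydride, O=S(=O)(OS(=O)(=O)C(F)(F)F)C(F)(F)F
Why: Chelation-controlled enol triflation of a β-keto ester, in which the lithium-chelated (Z)-enolate is O-sulfonylated so that OTf ends cis to CO2Et, the geometry later needed for lactonisation; no stereocentre is formed.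

Step 3
Reactants: 2 2-hydroxy-3-iodo-4,6-dimethoxybenzaldehyde; 4 ethyl (2Z)-3-(3,4-dimethoxyphenyl)-3-{[(trifluoromethyl)sulfonyl]oxy}prop-2-enoate; 5 bis(pinacolato)diboron
Product: 8 4-(3,4-dimethoxyphenyl)-5,7-dimethoxy-2-oxo-2H-chromene-8-carbaldehyde, via β-boryl enoate 6 (not isolated), via hydroxyaryl enoate 7 (not isolated)
Conditions: (a) 4 (1.3 equiv), 5 (1.3 equiv), PdCl2(PPh3)2 (3 mol%), PPh3 (6 mol%), KOPh (1.9 equiv), toluene, 50 °C; (b) 2 (1.0 equiv), SPhos Pd G3 (5 mol%), 3 M aq K3PO4 (4 equiv), dioxane, 90 °C; 1 M HCl work-up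
Reagents that add atoms: none
Why: Miyaura borylation inverts the polarity of the electrophilic β-carbon of 4 to give β-boryl enoate 6 (a β-acylvinyl anion, d3 homoenolate-type equivalent), whose Suzuki–Miyaura coupling with the di-ortho-substituted iodophenol 2 forms C4–C4a with retention of alkene geometry, so the ortho-phenoxide of 7 sits cis to the ester and lactonises in the same pot; the aldehyde and free phenol tolerate both Pd stages and no stereocentre is formed.

Step 4
Reactants: 8 4-(3,4-dimethoxyphenyl)-5,7-dimethoxy-2-oxo-2H-chromene-8-carbaldehyde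
Product: 10 8-hydroxy-4-(3,4-dimethoxyphenyl)-5,7-dimethoxy-2H-chromen-2-one, via aryl formate 9 (not isolated)
Conditions: mCPBA (1.3 equiv), CH2Cl2, 0 °C to rt; then K2CO3 (cat.), MeOH, 0 °C; AcOH quench
Reagents that add atoms: 3-chloroperoxybenzoic acid (mCPBA), OOC(=O)c1cccc(Cl)c1
Why: Dakin-type Baeyer–Villiger oxidation in which the electron-rich 2,4,6-trioxygenated aryl group migrates to give formate 9 while the electron-poor coumarin C3=C4 bond is inert to the peracid, and mild methanolysis then frees the 8-OH (any ring-opened coumarinate recloses on acidification) without touching the four methyl ethers.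

**Compound list**

1 | 2-hydroxy-4,6-dimethoxybenzaldehyde | COc1cc(OC)c(C=O)c(O)c1 | starting material
2 | 2-hydroxy-3-iodo-4,6-dimethoxybenzaldehyde | COc1cc(OC)c(I)c(O)c1C=O | intermediate
3 | ethyl 3-(3,4-dimethoxyphenyl)-3-oxopropanoate | CCOC(=O)CC(=O)c1ccc(OC)c(OC)c1 | starting material
4 | ethyl (2Z)-3-(3,4-dimethoxyphenyl)-3-{[(trifluoromethyl)sulfonyl]oxy}prop-2-enoate | CCOC(=O)/C=C(\OS(=O)(=O)C(F)(F)F)c1ccc(OC)c(OC)c1 | intermediate
5 | bis(pinacolato)diboron | CC1(C)OB(OC1(C)C)B1OC(C)(C)C(C)(C)O1 | starting material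
6 | ethyl (2E)-3-(3,4-dimethoxyphenyl)-3-(4,4,5,5-tetramethyl-1,3,2-dioxaborolan-2-yl)prop-2-enoate | CCOC(=O)/C=C(\B1OC(C)(C)C(C)(C)O1)c1ccc(OC)c(OC)c1 | intermediate
7 | ethyl (2Z)-3-(3,4-dimethoxyphenyl)-3-(3-formyl-2-hydroxy-4,6-dimethoxyphenyl)prop-2-enoate | CCOC(=O)/C=C(\c1c(O)c(C=O)c(OC)cc1OC)c1ccc(OC)c(OC)c1 | intermediate
8 | 4-(3,4-dimethoxyphenyl)-5,7-dimethoxy-2-oxo-2H-chromene-8-carbaldehyde | COc1ccc(-c2cc(=O)oc3c(C=O)c(OC)cc(OC)c23)cc1OC | intermediate
9 | 4-(3,4-dimethoxyphenyl)-5,7-dimethoxy-2-oxo-2H-chromen-8-yl formate | COc1ccc(-c2cc(=O)oc3c(OC=O)c(OC)cc(OC)c23)cc1OC | intermediate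
10 | 8-hydroxy-4-(3,4-dimethoxyphenyl)-5,7-dimethoxy-2H-chromen-2-one (8-hydroxy-5,7,3',4'-tetramethoxy-4-phenylcoumarin) | COc1ccc(-c2cc(=O)oc3c(O)c(OC)cc(OC)c23)cc1OC | target

**Step count and risks**

Total steps: 4. Longest linear sequence: 3 (steps 1, 3, 4 or steps 2, 3, 4).

Most likely to fail, step 3: The β-boryl enoate 6 may protodeboronate, or transmetalation onto the hindered aryl–Pd from 2 may be too slow. The fallback sets out from 2 and comes back at 8, joining the same two carbons by reductive alkyne hydroarylation instead of a boron reagent. Compound 2 is treated with ethyl 3-(3,4-dimethoxyphenyl)prop-2-ynoate F1 under Pd(OAc)2, HCO2K, DMF, 40–60 °C. F1 is made in one step from commercial 4-iodo-1,2-dimethoxybenzene and ethyl propiolate (PdCl2(PPh3)2, CuI, K2CO3, THF). Syn-carbopalladation puts the aryl group on the β-carbon and formate reduces the vinyl–Pd bond, giving ethyl (2E)-3-(3,4-dimethoxyphenyl)-3-(3-formyl-2-hydroxy-4,6-dimethoxyphenyl)prop-2-enoate F2, with the A ring trans to the ester. F2 is then isomerised through its quinone-methide-like phenoxide (DBU, toluene, 110 °C, or 365 nm light) and lactonises to 8.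

Second, step 1: Iodination may also occur at C5 (para to OH), giving an isomer that cannot lactonise. The fallback sets out from 1 and comes back at 8. It replaces innate SEAr selectivity by hydrogen-bond-directed delivery of halogen from an N-bromoamine to the position ortho to the phenol (NBS, i-Pr2NH, CH2Cl2, 0 °C). This gives 3-bromo-2-hydroxy-4,6-dimethoxybenzaldehyde F3, which is used as the electrophile in place of 2 in the step 3 cascade and reaches 8 through the same enoate 7.

Third, step 4: The peracid oxidation on the coumarin may give poor aryl migration or over-oxidation. The fallback sets out from 2 and comes back at 10, moving the oxidation ahead of the coupling. Compound 2 is an ortho-hydroxybenzaldehyde, the classical Dakin substrate, and H2O2/aq NaOH at 0 °C converts it to 3-iodo-4,6-dimethoxybenzene-1,2-diol F4. Coupling F4 with 6 under the step 3 conditions (rigorously degassed, one extra equivalent of K3PO4) gives ethyl (2Z)-3-(2,3-dihydroxy-4,6-dimethoxyphenyl)-3-(3,4-dimethoxyphenyl)prop-2-enoate F5. Only the hydroxyl ortho to the new C–C bond can reach the ester, so F5 lactonises directly to 10.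

**Further compounds**

F1 | step 3 | ethyl 3-(3,4-dimethoxyphenyl)prop-2-ynoate | CCOC(=O)C#Cc1ccc(OC)c(OC)c1
F2 | step 3 | ethyl (2E)-3-(3,4-dimethoxyphenyl)-3-(3-formyl-2-hydroxy-4,6-dimethoxyphenyl)prop-2-enoate | CCOC(=O)/C=C(/c1c(O)c(C=O)c(OC)cc1OC)c1ccc(OC)c(OC)c1
F3 | step 1 | 3-bromo-2-hydroxy-4,6-dimethoxybenzaldehyde | COc1cc(OC)c(Br)c(O)c1C=O
F4 | step 4 | 3-iodo-4,6-dimethoxybenzene-1,2-diol | COc1cc(OC)c(I)c(O)c1O
F5 | step 4 | ethyl (2Z)-3-(2,3-dihydroxy-4,6-dimethoxyphenyl)-3-(3,4-dimethoxyphenyl)prop-2-enoate | CCOC(=O)/C=C(\c1c(O)c(O)c(OC)cc1OC)c1ccc(OC)c(OC)c1
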